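Everything rests on cutting the side chain at C12–C13 and C14–C15 (decalin ring carbons C1–C10 with C8=C9, chain C11–C15, butenolide ring C16–C19). One three-component step, syn-carbocupration of silyl-protected propargyl alcohol followed by alkynylation of the alkenylcopper, makes both bonds and exploits the trisubstituted C13=C14 olefin, whose C12 and C15 are cis and whose CH2OH carbon is trans to C15: the imprint of syn carbon/copper addition across a terminal alkyne. The precursor is the sixteen-carbon homodrimenyl Grignard reagent carrying the C8=C9 olefin and the C5 and C10 stereocenters of (+)-sclareolide. The butenolide ring is closed last by Sonogashira coupling–lactonisation.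

Key step: step 10

Assumption: the target's C5 and C10 configuration is that of (+)-sclareolide (both SMILES agree), so no stereocenter has to be made; lactol 2 is used as its C12 epimer mixture, which converges in step 2; in compounds 1–3 "C12" means the lactone carbon that is excised, and from step 5 on the carbon delivered by CH2I2 takes its place in the chain.

Step 1
Reactants: 1 (+)-sclareolide
Product: 2 sclareolide lactol [(3aR,5aS,9aS,9bR)-3a,6,6,9a-tetramethyldodecahydronaphtho[2,1-b]furan-2-ol; both C12 epimers]
Conditions: i-Bu2AlH, CH2Cl2, −78 °C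
Reagents that add atoms: none
Why: Partial reduction of the γ-lactone: at −78 °C the tetrahedral O–Al(i-Bu)2 hemiacetal persists until work-up, so the carbonyl is taken only to the lactol and none of the four stereocenters is touched.

Step 2
Reactants: 2 sclareolide lactol
Product: 3 11-iododriman-8α-yl formate [(1R,2R,4aS,8aS)-1-(iodomethyl)-2,5,5,8a-tetramethyldecahydronaphthalen-2-yl formate]
Conditions: PhI(OAc)2, I2, cyclohexane/CH2Cl2, visible light, rt
Reagents that add atoms: iodine, II
Why: Suárez alkoxy-radical fragmentation: the anomeric O–I hypoiodite formed in the flask is homolysed by light and the alkoxy radical undergoes β-scission of C11–C12, which leaves the old lactone carbon as a formate on the C8 oxygen and a primary C11 radical that is trapped by iodine, with C8 and C9 untouched.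

Step 3
Reactants: 3 11-iododriman-8α-yl formate
Product: 4 drim-9(11)-en-8α-yl formate [(2R,4aS,8aS)-2,5,5,8a-tetramethyl-1-methylidenedecahydronaphthalen-2-yl formate]
Conditions: AgF, pyridine, rt, dark
Reagents that add atoms: none
Why: Silver-assisted dehydroiodination (E2-type elimination) of the primary iodide, for which C9–H is the only β-hydrogen, so that the exocyclic C9=C11 olefin is the only possible alkene and the formate is left in place by the non-nucleophilic medium.

Step 4
Reactants: 4 drim-9(11)-en-8α-yl formate
Product: 5 drim-9(11)-en-8α-ol [(2R,4aS,8aS)-2,5,5,8a-tetramethyl-1-methylidenedecahydronaphthalen-2-ol]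
Conditions: K2CO3 (cat.), MeOH, rt
Reagents that add atoms: none
Why: Base-catalysed methanolysis (transesterification) of the formate, the most labile of esters even on a tertiary oxygen; the C8–O bond is not broken, so the 8α configuration is kept.

Step 5
Reactants: 5 drim-9(11)-en-8α-ol
Product: 6 spirocyclopropyl carbinol [(2'R,4a'S,8a'S)-2',5',5',8a'-tetramethyl-3',4',4a',5',6',7',8',8a'-octahydro-2'H-spiro[cyclopropane-1,1'-naphthalen]-2'-ol; cyclopropane spiro-fused at C9]
Conditions: Et2Zn, CH2I2, CH2Cl2, 0 °C → rt
Reagents that add atoms: diiodomethane, ICI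
Why: Hydroxyl-directed Simmons–Smith cyclopropanation with Et2Zn/CH2I2: the C8 alkoxide (ROZnEt) holds the zinc carbenoid next to the 1,1-disubstituted C9=C11 olefin and speeds its methylenation; the spiro carbon C9 carries two like CH2 groups and is no stereocenter, so the face of attack is immaterial.

Step 6
Reactants: 6 spirocyclopropyl carbinol
Product: 7 homodrimenyl bromide [(4aS,8aS)-1-(2-bromoethyl)-2,5,5,8a-tetramethyl-3,4,4a,5,6,7,8,8a-octahydronaphthalene]
Conditions: 48% aq HBr, Et2O, 0 °C
Reagents that add atoms: hydrogen bromide, Br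
Why: Julia cyclopropylcarbinyl–homoallyl rearrangement: protonation and loss of water from the tertiary C8 alcohol give a cyclopropylcarbinyl cation that bromide opens at a ring CH2, which places the double bond at C8=C9 and nowhere else and gives the primary bromide; the C8 stereocenter is removed on purpose.

Step 7
Reactants: 7 homodrimenyl bromide
Product: 8 2-[(4aS,8aS)-2,5,5,8a-tetramethyl-3,4,4a,5,6,7,8,8a-octahydronaphthalen-1-yl]ethylmagnesium bromide (titrated THF solution)
Conditions: Mg turnings (I2-activated), THF, 35–45 °C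
Reagents that add atoms: magnesium, [Mg]
Why: Grignard formation by insertion of magnesium into the primary C–Br bond; the homoallyl–cyclopropylcarbinyl equilibrium of the reagent lies on the open-chain side and only exchanges the two CH2 groups, so the constitution is safe.

Step 8
Reactants: 9 propargyl alcohol
Product: 10 triisopropyl(prop-2-yn-1-yloxy)silane
Conditions: TIPSCl, imidazole, CH2Cl2, rt
Reagents that add atoms: chlorotriisopropylsilane, CC(C)[Si](Cl)(C(C)C)C(C)C
Why: Standard silyl ether formation of a primary alcohol (TIPSCl/imidazole); the bulky, weakly basic OSi(i-Pr)3 group is chosen because the key step needs an oxygen that does not bind copper.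

Step 9
Reactants: 11 ethynyltrimethylsilane
Product: 12 (bromoethynyl)trimethylsilane (used as a solution)
Conditions: NBS (1.05 equiv), AgNO3 (cat.), acetone, rt
Reagents that add atoms: N-bromosuccinimide, O=C1CCC(=O)N1Br
Why: AgNO3-catalysed bromination of the terminal alkyne C–H with NBS, which with one equivalent of NBS is faster than bromodesilylation at the silicon-bearing carbon.

Step 10
Reactants: 8 homodrimenylethyl Grignard reagent; 10 triisopropyl(prop-2-yn-1-yloxy)silane; 12 (bromoethynyl)trimethylsilane
Product: 15 (E)-enyne triisopropyl{[(2E)-2-{2-[(4aS,8aS)-2,5,5,8a-tetramethyl-3,4,4a,5,6,7,8,8a-octahydronaphthalen-1-yl]ethyl}-5-(trimethylsilyl)pent-2-en-4-yn-1-yl]oxy}silane, via alkylcopper–MgBr2 reagent 13 (not isolated), via (E)-alkenylcopper 14 (not isolated)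
Conditions: CuBr·SMe2 (1 equiv), THF/Me2S, −45 °C; 10, −45 → −20 °C; TMEDA, 12, −20 °C → rt
Reagents that add atoms: none
Why: Transmetalation of 8 with CuBr·SMe2 gives the alkylcopper–magnesium bromide reagent 13 (RCu·MgBr2), which π-complexes the terminal alkyne of 10 and inserts it in a concerted four-centre syn addition that delivers C12 to the internal carbon C13 and copper to the terminal carbon C14, giving the configurationally stable alkenylcopper 14. TMEDA then activates 14 for coupling with the 1-bromoalkyne 12 (oxidative addition at monovalent copper, reductive elimination from trivalent copper), which forms C14–C15 with retention, so that C12 and C15 end up cis and the olefin is E. The closest known reaction type is the Normant carbocupration of terminal alkynes by RCu·MgBr2 followed by alkynylation of the alkenylcopper with a 1-haloalkyne. No ring is closed and no stereocenter is made; the only stereochemical element is the C13=C14 geometry, which follows from syn addition and retention. The step needs branched regiochemistry (C12 to C13, not to C14) and addition instead of deprotonation of the alkyne C–H: the bulky, weakly Lewis-basic OSi(i-Pr)3 group and the coordinating solvent THF deny the ether oxygen the copper chelation that would steer the alkyl group to C14 (and on to an allene by β-elimination), while the low basicity of the alkylcopper below −20 °C favours insertion. The tetrasubstituted C8=C9 olefin and the silyl ether are inert to the organocopper species, and the copper brought in by CuBr·SMe2 leaves as CuBr.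

Step 11
Reactants: 15 (E)-enyne bis-silyl compound
Product: 16 (2E)-2-{2-[(4aS,8aS)-2,5,5,8a-tetramethyl-3,4,4a,5,6,7,8,8a-octahydronaphthalen-1-yl]ethyl}pent-2-en-4-yn-1-ol
Conditions: Bu4NF (2.5 equiv), THF, 0 °C → rt
Reagents that add atoms: none
Why: Fluoride-induced desilylation: Bu4NF cleaves the alkynyl C–SiMe3 bond and the primary O–Si(i-Pr)3 bond in the same flask, which frees both functions before the base-sensitive ylidene butenolide exists; the CH2OH group is trans to the alkyne and cannot add to it.

Step 12
Reactants: 17 but-2-ynoic acid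
Product: 18 (Z)-3-iodobut-2-enoic acid
Conditions: NaI, AcOH, 110 °C
Reagents that add atoms: sodium iodide (NaI), [Na+].[I-]
Why: Hydroiodination of the ynoic acid by conjugate addition of iodide and protonation, an overall anti addition that gives the (Z)-β-iodo acid with iodine cis to CO2H.

Step 13
Reactants: 16 (E)-enynol; 18 (Z)-3-iodobut-2-enoic acid
Product: 20 target (5Z)-5-[(2E)-3-(hydroxymethyl)-5-[(4aS,8aS)-2,5,5,8a-tetramethyl-3,4,4a,5,6,7,8,8a-octahydronaphthalen-1-yl]pent-2-en-1-ylidene]-4-methylfuran-2(5H)-one, via (2Z,6E)-dienynoic acid 19 (not isolated)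
Conditions: Pd(PPh3)4 (5 mol %), CuI (10 mol %), Et3N, MeCN (degassed), rt
Reagents that add atoms: none
Why: Tandem Sonogashira coupling–lactonisation: coupling at the C–I bond with retention gives the (2Z)-en-4-ynoic acid 19, whose carboxylate lies cis to the alkyne and adds to metal-activated C16 in a 5-exo-dig anti fashion, and protonation then gives the C16–O bond and the (Z)-C15=C16 ylidene of the butenolide; the tetrasubstituted olefin and the free allylic alcohol are spectators.

Compound list

1 | (+)-sclareolide, (3aR,5aS,9aS,9bR)-3a,6,6,9a-tetramethyldecahydronaphtho[2,1-b]furan-2(1H)-one | O=C1C[C@H]2[C@](C)(O1)CC[C@H]3C(C)(C)CCC[C@]23C | starting material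
2 | sclareolide lactol, (3aR,5aS,9aS,9bR)-3a,6,6,9a-tetramethyldodecahydronaphtho[2,1-b]furan-2-ol (C12 epimers) | OC1C[C@H]2[C@](C)(O1)CC[C@H]3C(C)(C)CCC[C@]23C | intermediate
3 | 11-iododriman-8α-yl formate, (1R,2R,4aS,8aS)-1-(iodomethyl)-2,5,5,8a-tetramethyldecahydronaphthalen-2-yl formate | IC[C@H]1[C@](C)(OC=O)CC[C@H]2C(C)(C)CCC[C@]12C | intermediate
4 | drim-9(11)-en-8α-yl formate, (2R,4aS,8aS)-2,5,5,8a-tetramethyl-1-methylidenedecahydronaphthalen-2-yl formate | C=C1[C@](C)(OC=O)CC[C@H]2C(C)(C)CCC[C@]12C | intermediate
5 | drim-9(11)-en-8α-ol, (2R,4aS,8aS)-2,5,5,8a-tetramethyl-1-methylidenedecahydronaphthalen-2-ol | C=C1[C@](C)(O)CC[C@H]2C(C)(C)CCC[C@]12C | intermediate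
6 | spirocyclopropyl carbinol, (2'R,4a'S,8a'S)-2',5',5',8a'-tetramethyl-3',4',4a',5',6',7',8',8a'-octahydro-2'H-spiro[cyclopropane-1,1'-naphthalen]-2'-ol | C1CC13[C@](C)(O)CC[C@H]2C(C)(C)CCC[C@]32C | intermediate
7 | homodrimenyl bromide, (4aS,8aS)-1-(2-bromoethyl)-2,5,5,8a-tetramethyl-3,4,4a,5,6,7,8,8a-octahydronaphthalene | BrCCC1=C(C)CC[C@H]2C(C)(C)CCC[C@]12C | intermediate
8 | 2-[(4aS,8aS)-2,5,5,8a-tetramethyl-3,4,4a,5,6,7,8,8a-octahydronaphthalen-1-yl]ethylmagnesium bromide | Br[Mg]CCC1=C(C)CC[C@H]2C(C)(C)CCC[C@]12C | intermediate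
9 | propargyl alcohol (prop-2-yn-1-ol) | C#CCO | starting material
10 | triisopropyl(prop-2-yn-1-yloxy)silane | C#CCO[Si](C(C)C)(C(C)C)C(C)C | intermediate
11 | ethynyltrimethylsilane | C#C[Si](C)(C)C | starting material
12 | (bromoethynyl)trimethylsilane | BrC#C[Si](C)(C)C | intermediate
13 | {2-[(4aS,8aS)-2,5,5,8a-tetramethyl-3,4,4a,5,6,7,8,8a-octahydronaphthalen-1-yl]ethyl}copper, as its MgBr2 complex | [Cu]CCC1=C(C)CC[C@H]2C(C)(C)CCC[C@]12C | intermediate
14 | [(1E)-4-[(4aS,8aS)-2,5,5,8a-tetramethyl-3,4,4a,5,6,7,8,8a-octahydronaphthalen-1-yl]-2-{[(triisopropylsilyl)oxy]methyl}but-1-en-1-yl]copper (Cu cis to C12) | [Cu]/C=C(/CO[Si](C(C)C)(C(C)C)C(C)C)CCC1=C(C)CC[C@H]2C(C)(C)CCC[C@]12C | intermediate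
15 | triisopropyl{[(2E)-2-{2-[(4aS,8aS)-2,5,5,8a-tetramethyl-3,4,4a,5,6,7,8,8a-octahydronaphthalen-1-yl]ethyl}-5-(trimethylsilyl)pent-2-en-4-yn-1-yl]oxy}silane | C[Si](C)(C)C#C/C=C(/CO[Si](C(C)C)(C(C)C)C(C)C)CCC1=C(C)CC[C@H]2C(C)(C)CCC[C@]12C | intermediate
16 | (2E)-2-{2-[(4aS,8aS)-2,5,5,8a-tetramethyl-3,4,4a,5,6,7,8,8a-octahydronaphthalen-1-yl]ethyl}pent-2-en-4-yn-1-ol | C#C/C=C(/CO)CCC1=C(C)CC[C@H]2C(C)(C)CCC[C@]12C | intermediate
17 | but-2-ynoic acid | CC#CC(=O)O | starting material
18 | (Z)-3-iodobut-2-enoic acid | C/C(I)=C/C(=O)O | intermediate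
19 | (2Z,6E)-7-(hydroxymethyl)-3-methyl-9-[(4aS,8aS)-2,5,5,8a-tetramethyl-3,4,4a,5,6,7,8,8a-octahydronaphthalen-1-yl]nona-2,6-dien-4-ynoic acid | C/C(C#C/C=C(/CO)CCC1=C(C)CC[C@H]2C(C)(C)CCC[C@]12C)=C/C(=O)O | intermediate
20 | (5Z)-5-[(2E)-3-(hydroxymethyl)-5-[(4aS,8aS)-2,5,5,8a-tetramethyl-3,4,4a,5,6,7,8,8a-octahydronaphthalen-1-yl]pent-2-en-1-ylidene]-4-methylfuran-2(5H)-one | CC1=CC(=O)O/C1=C\C=C(\CO)CCC1=C(C)CC[C@H]2C(C)(C)CCC[C@]12C | target

Total step count: 13. Longest linear sequence: 10 steps (steps 1–7, 10, 11 and 13).

Steps most likely to fail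

Step 10. The alkylcopper may deprotonate the alkyne C–H or add with the reverse orientation and then lose silyloxide to an allene. In the second stage, bromine–copper exchange with the bromoalkyne and oxidative dimerisation may consume the alkenylcopper before C14–C15 forms. The fallback sets out from 8 and 10 and divides the two bond formations between two metals. The carbocupration is run as before to the alkenylcopper 14, which is quenched with I2 at −45 °C; this should proceed with retention and give the isolable (E)-alkenyl iodide F1, from which allene and protonated by-products can be removed. F1 is then joined to 11 by Sonogashira coupling (PdCl2(PPh3)2, CuI, Et3N, rt), which returns to the route at 15.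

Step 6. The cyclopropylcarbinyl cation may escape by ring expansion to a cyclobutyl cation or by proton loss with the three-membered ring intact, and HBr may add to the new olefin. The fallback sets out from 1 and keeps both side-chain carbons of the lactone. LiAlH4 reduction should give the 8α,12-diol F2, and Ac2O/pyridine should acetylate only the primary hydroxyl to the hydroxy acetate F3. Dehydration of the tertiary alcohol under equilibrating conditions (PPh3/I2, CH2Cl2, rt) is expected to favour the tetrasubstituted olefin of the homodrimenyl acetate F4; the Δ7 and exocyclic isomers would be removed on AgNO3-impregnated silica. Methanolysis (K2CO3, MeOH) then gives the homodrimenol F5, and Appel bromination (CBr4, PPh3) returns to the route at 7.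

Step 13. The enynoic acid may close in the 6-endo mode to a 2-pyranone, or the free acid may slow the coupling so that oxidative dimerisation of the enyne takes over. The fallback sets out from 16 and 18 and separates coupling from ring closure. Acid 18 is esterified (MeI, K2CO3, DMF) to methyl (Z)-3-iodobut-2-enoate F6, which is Sonogashira-coupled with 16 (PdCl2(PPh3)2, CuI, Et3N) to the methyl dienynoate F7. Saponification (LiOH, THF/H2O) gives 19, now isolated, and lactonisation with catalytic AgNO3 in MeOH, a known 5-exo-selective closure of (Z)-2-en-4-ynoic acids, returns to the route at 20.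

Further compounds

F1 | step 10 | {[(2E)-3-iodo-2-{2-[(4aS,8aS)-2,5,5,8a-tetramethyl-3,4,4a,5,6,7,8,8a-octahydronaphthalen-1-yl]ethyl}prop-2-en-1-yl]oxy}triisopropylsilane | I/C=C(/CO[Si](C(C)C)(C(C)C)C(C)C)CCC1=C(C)CC[C@H]2C(C)(C)CCC[C@]12C
F2 | step 6 | (1R,2R,4aS,8aS)-1-(2-hydroxyethyl)-2,5,5,8a-tetramethyldecahydronaphthalen-2-ol | OCC[C@H]1[C@](C)(O)CC[C@H]2C(C)(C)CCC[C@]12C
F3 | step 6 | 2-[(1R,2R,4aS,8aS)-2-hydroxy-2,5,5,8a-tetramethyldecahydronaphthalen-1-yl]ethyl acetate | CC(=O)OCC[C@H]1[C@](C)(O)CC[C@H]2C(C)(C)CCC[C@]12C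
F4 | step 6 | 2-[(4aS,8aS)-2,5,5,8a-tetramethyl-3,4,4a,5,6,7,8,8a-octahydronaphthalen-1-yl]ethyl acetate | CC(=O)OCCC1=C(C)CC[C@H]2C(C)(C)CCC[C@]12C
F5 | step 6 | 2-[(4aS,8aS)-2,5,5,8a-tetramethyl-3,4,4a,5,6,7,8,8a-octahydronaphthalen-1-yl]ethanol | OCCC1=C(C)CC[C@H]2C(C)(C)CCC[C@]12C
F6 | step 13 | methyl (Z)-3-iodobut-2-enoate | C/C(I)=C/C(=O)OC
F7 | step 13 | methyl (2Z,6E)-7-(hydroxymethyl)-3-methyl-9-[(4aS,8aS)-2,5,5,8a-tetramethyl-3,4,4a,5,6,7,8,8a-octahydronaphthalen-1-yl]nona-2,6-dien-4-ynoate | C/C(C#C/C=C(/CO)CCC1=C(C)CC[C@H]2C(C)(C)CCC[C@]12C)=C/C(=O)OC
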